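**Plan**
- Retrosynthesis: C16=C17 is cut first (Mannich methylenation of a C15 ketone), then C9–C11 and C8–C15 together, then C8–C14 (lactone enolate alkylation), then C9–C10 with the lactone C–O bond (epoxide/acrylate radical annulation on ring A).
- Enabling feature: C9 and C8 are the β- and α-carbons of the 7,20-lactone, so a C8=C9 unsaturated spirolactone with a symmetric C13 bis(2-oxoethyl) arm on C14 can close ring C (C9–C11) and ring D (C8–C15) in one SmI2 reduction.
- Forward order: ring A → spiro δ-lactone → C8 arm → C8=C9 → acetates at C1/C6 (placed before C11–OH exists) → dialdehyde → rings C and D → C15 ketone → C16 methylene.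
- Stereochemistry: C5 from a copper-catalysed asymmetric conjugate addition, C1 from a substrate-controlled Luche reduction, C10 from radical addition away from the axial C4 methyl, and C9, C11, C13, C8 in the cascade under control of C10 and a chair transition state.

Key step: step 16

Remark: ent-kaurane numbering (C1–C20) is used for atoms throughout; centres that are destroyed or converge later (the spiro-epoxide carbon of 9, C8 of 17 and 19, C16 of 28) are carried as epimer mixtures.

**Step 1**
Reactants: 1 4,4-dimethylcyclohex-2-en-1-one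
Product: 3 (2R,3S)-2-[(dimethylamino)methyl]-3-{[dimethyl(phenyl)silyl]methyl}-4,4-dimethylcyclohexan-1-one, via magnesium enolate 2 (not isolated)
Conditions: CuBr·SMe2 (5 mol %), 1-[2-(diphenylphosphino)ferrocenyl]ethyldicyclohexylphosphine (Josiphos, 6 mol %), PhMe2SiCH2MgCl, t-BuOMe, −78 °C; then Me2N=CH2+ I−, THF, −78 °C → rt
Reagents that add atoms: (dimethylphenylsilyl)methylmagnesium chloride, C[Si](C)(C[Mg]Cl)c1ccccc1; Eschenmoser's salt, C=[N+](C)C.[I-]
Why: Copper-catalysed asymmetric conjugate addition of a Grignard reagent (a hydroxymethyl equivalent) sets C5 under control of the ferrocenyl diphosphine, whose antipode is to be chosen so that the 3S adduct results, and the regiodefined magnesium enolate is trapped at C10 by the iminium salt (Mannich reaction) trans to the new substituent.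

**Step 2**
Reactants: 3 (2R,3S)-2-[(dimethylamino)methyl]-3-{[dimethyl(phenyl)silyl]methyl}-4,4-dimethylcyclohexan-1-one
Product: 5 (R)-3-{[dimethyl(phenyl)silyl]methyl}-4,4-dimethyl-2-methylidenecyclohexan-1-one, via ammonium iodide 4 (not isolated)
Conditions: MeI, THF, rt; then NaHCO3 (aq), CH2Cl2, rt
Reagents that add atoms: none
Why: Exhaustive N-methylation and base-induced Hofmann-type (E1cB) elimination of trimethylamine give the exocyclic enone without touching C5.

**Step 3**
Reactants: 5 (R)-3-{[dimethyl(phenyl)silyl]methyl}-4,4-dimethyl-2-methylidenecyclohexan-1-one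
Product: 6 (1S,3R)-3-{[dimethyl(phenyl)silyl]methyl}-4,4-dimethyl-2-methylidenecyclohexan-1-ol
Conditions: NaBH4, CeCl3·7H2O, MeOH, −78 °C
Reagents that add atoms: none
Why: Luche 1,2-reduction, in which hydride adds axially to the conformer with the C5 side chain equatorial (and anti to that chain if it is axial), so the C1 carbinol should form 1,3-cis to the C5 substituent.

**Step 4**
Reactants: 6 (1S,3R)-3-{[dimethyl(phenyl)silyl]methyl}-4,4-dimethyl-2-methylidenecyclohexan-1-ol
Product: 7 (1S,3R)-3-(hydroxymethyl)-4,4-dimethyl-2-methylidenecyclohexan-1-ol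
Conditions: KH, t-BuOOH, DMF, 0 °C → rt; then Bu4NF, 60 °C
Reagents that add atoms: tert-butyl hydroperoxide, CC(C)(C)OO
Why: Fleming–Tamao oxidation under nucleophilic peroxide/fluoride conditions converts C–Si into C–OH and spares the 1,1-disubstituted alkene that electrophilic dephenylation would attack.

**Step 5**
Reactants: 7 (1S,3R)-3-(hydroxymethyl)-4,4-dimethyl-2-methylidenecyclohexan-1-ol
Product: 8 tert-butyl{[(1S,3R)-3-{[(tert-butyldimethylsilyl)oxy]methyl}-4,4-dimethyl-2-methylidenecyclohexyl]oxy}dimethylsilane
Conditions: TBSOTf, 2,6-lutidine, CH2Cl2, −78 → 0 °C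
Reagents that add atoms: tert-butyldimethylsilyl triflate, CC(C)(C)[Si](C)(C)OS(=O)(=O)C(F)(F)F
Why: Silyl triflate silylation protects the hindered allylic secondary and the primary hydroxyl as base-stable ethers for the enolate steps.

**Step 6**
Reactants: 8 tert-butyl{[(1S,3R)-3-{[(tert-butyldimethylsilyl)oxy]methyl}-4,4-dimethyl-2-methylidenecyclohexyl]oxy}dimethylsilane
Product: 9 (4S,8S)-4-[(tert-butyldimethylsilyl)oxy]-8-{[(tert-butyldimethylsilyl)oxy]methyl}-7,7-dimethyl-1-oxaspiro[2.5]octane (spiro-carbon epimers)
Conditions: mCPBA, NaHCO3, CH2Cl2, 0 °C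
Reagents that add atoms: 3-chloroperbenzoic acid, OOC(=O)c1cccc(Cl)c1
Why: Buffered Prilezhaev epoxidation of the only alkene; the configuration of the spiro-epoxide carbon is irrelevant because it becomes a planar radical in step 7.

**Step 7**
Reactants: 9 (4S,8S)-4-[(tert-butyldimethylsilyl)oxy]-8-{[(tert-butyldimethylsilyl)oxy]methyl}-7,7-dimethyl-1-oxaspiro[2.5]octane; 10 2,2,2-trifluoroethyl acrylate
Product: 11 (6S,7R,11S)-11-[(tert-butyldimethylsilyl)oxy]-7-{[(tert-butyldimethylsilyl)oxy]methyl}-8,8-dimethyl-2-oxaspiro[5.5]undecan-3-one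
Conditions: Cp2TiCl2 (cat.), Zn, 2,4,6-collidine·HCl, THF, rt
Reagents that add atoms: none
Why: Nugent–RajanBabu opening of the epoxide by Cp2TiCl gives the tertiary C10 radical, which undergoes Giese addition to the acrylate on the face away from the axial C4 methyl (C9 equatorial, trans to the C1 and C5 substituents), and the C20 titanium alkoxide lactonises onto the activated trifluoroethyl ester.

**Step 8**
Reactants: 12 diethyl diallylmalonate
Product: 13 ethyl 2-allylpent-4-enoate
Conditions: LiCl, H2O, DMSO, 160 °C
Reagents that add atoms: none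
Why: Krapcho dealkoxycarbonylation removes one ester group of the disubstituted malonate.

**Step 9**
Reactants: 13 ethyl 2-allylpent-4-enoate
Product: 14 2-allylpent-4-en-1-ol
Conditions: LiAlH4, Et2O, 0 °C
Reagents that add atoms: none
Why: Hydride reduction of the ester to the primary alcohol.

**Step 10**
Reactants: 14 2-allylpent-4-en-1-ol
Product: 15 4-(iodomethyl)hepta-1,6-diene
Conditions: I2, PPh3, imidazole, CH2Cl2, 0 °C → rt
Reagents that add atoms: iodine, II
Why: Appel-type iodination of the primary alcohol.

**Step 11**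
Reactants: 11 (6S,7R,11S)-11-[(tert-butyldimethylsilyl)oxy]-7-{[(tert-butyldimethylsilyl)oxy]methyl}-8,8-dimethyl-2-oxaspiro[5.5]undecan-3-one; 15 4-(iodomethyl)hepta-1,6-diene
Product: 17 (6S,7R,11S)-11-[(tert-butyldimethylsilyl)oxy]-7-{[(tert-butyldimethylsilyl)oxy]methyl}-8,8-dimethyl-4-[2-(prop-2-en-1-yl)pent-4-en-1-yl]-2-oxaspiro[5.5]undecan-3-one (C8 epimers), via lithium enolate 16 (not isolated)
Conditions: LiN(i-Pr)2, THF, −78 °C; then 15, HMPA, −78 → 0 °C
Reagents that add atoms: none
Why: Alkylation of the lactone lithium enolate at C8 by the primary iodide in the presence of HMPA; the C8 configuration is not controlled and is removed in step 12.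

**Step 12**
Reactants: 17 C8-alkylated spirolactone (name as in step 11)
Product: 20 (6S,7R,11S)-11-[(tert-butyldimethylsilyl)oxy]-7-{[(tert-butyldimethylsilyl)oxy]methyl}-8,8-dimethyl-4-[2-(prop-2-en-1-yl)pent-4-en-1-yl]-2-oxaspiro[5.5]undec-4-en-3-one, via lithium enolate 18 (not isolated), via selenide 19 (not isolated)
Conditions: LiN(i-Pr)2, THF, −78 °C; PhSeBr; then H2O2, pyridine, CH2Cl2, 0 °C → rt
Reagents that add atoms: none
Why: α-Selenenylation of the enolate and selenoxide syn-elimination toward the ring hydrogen at C9 should give the endocyclic C8=C9 enoate, as is usual for α-alkyl δ-lactones.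

**Step 13**
Reactants: 20 C8=C9 unsaturated spirolactone bis(silyl ether) (name as in step 12)
Product: 21 (6S,7R,11S)-11-hydroxy-7-(hydroxymethyl)-8,8-dimethyl-4-[2-(prop-2-en-1-yl)pent-4-en-1-yl]-2-oxaspiro[5.5]undec-4-en-3-one
Conditions: HF·pyridine, pyridine, THF, 0 °C → rt
Reagents that add atoms: none
Why: Fluoride cleavage of both silyl ethers under buffered acidic conditions, which avoid alkoxide-driven translactonisation of C1–OH onto C7 and oxa-Michael addition of C6–OH to C9; the diol is acetylated at once.

**Step 14**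
Reactants: 21 unsaturated spirolactone diol (name as in step 13)
Product: 22 [(6S,7R,11S)-11-acetoxy-8,8-dimethyl-3-oxo-4-[2-(prop-2-en-1-yl)pent-4-en-1-yl]-2-oxaspiro[5.5]undec-4-en-7-yl]methyl acetate
Conditions: Ac2O, DMAP, pyridine, CH2Cl2, 0 °C → rt
Reagents that add atoms: acetic anhydride, CC(=O)OC(C)=O
Why: DMAP-catalysed acetylation installs the two acetates of the target before C11–OH exists, so no selective acylation is needed later.

**Step 15**
Reactants: 22 unsaturated spirolactone diacetate diene (name as in step 14)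
Product: 23 [(6S,7R,11S)-11-acetoxy-8,8-dimethyl-3-oxo-4-[4-oxo-2-(2-oxoethyl)butyl]-2-oxaspiro[5.5]undec-4-en-7-yl]methyl acetate
Conditions: O3, pyridine, CH2Cl2, −78 °C
Reagents that add atoms: ozone, [O-][O+]=O
Why: Ozonolysis in the presence of pyridine gives the aldehydes without a separate reductive work-up and should cleave the two electron-rich terminal alkenes much faster than the hindered, electron-poor C8=C9 bond.

**Step 16**
Reactants: 23 C8=C9 unsaturated spirolactone dialdehyde (name as in step 15)
Product: 25 tetracyclic lactone 1,6-diacetate 11,15-diol (rings A, lactone, C and D; C11–OH axial on ring C and syn to the C15–C16 bridge; C15–OH syn to the lactone carbonyl; C16 is CH2), via samarium enolate 24 (not isolated)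
Conditions: SmI2 (2.5 equiv, added over 2 h), THF, −78 °C, 2 mM; then H2O/aq. NH4Cl
Reagents that add atoms: none
Why: SmI2 reduces one aldehyde to a ketyl that adds to C9, the β-carbon of the lactone enoate (polarity-matched ketyl–olefin addition), and a second electron turns the C8 radical into a trivalent-samarium enolate that adds to the other aldehyde; the closest known reactions are SmI2 ketyl additions to α-alkylated unsaturated lactones terminated by aldol addition in dialdehyde cascades. Ring C closes 6-endo-trig (tether through the α-carbon C8) and ring D closes 5-exo-trig by the aldol (C8–C15). C9 is set by the spiro centre C10: the ketyl should approach the lactone face flanked by C1, away from C5 with its acetoxymethyl group buttressed by the C4 methyls. C11 and C13 follow from a chair transition state with C10, the samarium-bound oxygen and the spectator arm all equatorial, which also decides which of the two diastereotopic arms reacts; C8 follows from C13 because the spectator arm can reach the enolate only on its own face, and C15 (hydroxyl syn to C7 through a chelated transition state) is erased in step 17. The step needs chemoselectivity over pinacol closure of the two aldehydes and over acyl transfer from the acetates: ketyl formation is rate-limiting and the ketyl is consumed intramolecularly by the activated alkene, so SmI2 is added slowly at high dilution and −78 °C, where esters are inert.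

**Step 17**
Reactants: 25 tetracyclic lactone 1,6-diacetate 11,15-diol
Product: 26 tetracyclic lactone 1,6-diacetate with C15 ketone and free C11–OH (16,17-dihydro-17-nor analogue of the target)
Conditions: Dess–Martin periodinane (1.1 equiv), pyridine, CH2Cl2, 0 °C
Reagents that add atoms: none
Why: Dess–Martin oxidation should take the more accessible exo C15 carbinol on the cyclopentane in preference to the C11 carbinol, which is axial, lies under the C15–C16 bridge and is flanked by the spiro centre.

**Step 18**
Reactants: 26 C15 ketone with free C11–OH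
Product: 28 16-[(dimethylamino)methyl] derivative of 26 (C16 epimers), via bis(trimethylsilyl) enol ether 27 (not isolated)
Conditions: Me3SiOTf, Et3N, CH2Cl2, 0 °C; then Me2N=CH2+ I−, rt; then citric acid, MeOH, 0 °C
Reagents that add atoms: Eschenmoser's salt, C=[N+](C)C.[I-]
Why: Soft enolisation can occur only toward C16 because C8 is quaternary, C11–OH is silylated transiently, the silyl enol ether undergoes a Mannich reaction with the iminium salt, and mild acid then frees C11–OH.

**Step 19**
Reactants: 28 C16 Mannich base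
Product: 30 Rabdosin B, via ammonium iodide 29 (not isolated)
Conditions: MeI, CH2Cl2, rt; then NaHCO3 (aq), rt
Reagents that add atoms: none
Why: Quaternisation and Hofmann-type elimination unveil the C16=C17 exocyclic enone under conditions that leave the acetates, the lactone and the free C11 hydroxyl untouched.

**Compound list**
1 | 4,4-dimethylcyclohex-2-en-1-one | CC1(C)CCC(=O)C=C1 | starting material
2 | chloromagnesium enolate of (S)-3-{[dimethyl(phenyl)silyl]methyl}-4,4-dimethylcyclohexanone (formed in situ) | C[Si](C)(C[C@H]1C=C(O[Mg]Cl)CCC1(C)C)c1ccccc1 | intermediate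
3 | (2R,3S)-2-[(dimethylamino)methyl]-3-{[dimethyl(phenyl)silyl]methyl}-4,4-dimethylcyclohexan-1-one | CN(C)C[C@@H]1C(=O)CCC(C)(C)[C@H]1C[Si](C)(C)c1ccccc1 | intermediate
4 | N-methyl quaternary ammonium iodide of 3 (formed in situ) | C[N+](C)(C)C[C@@H]1C(=O)CCC(C)(C)[C@H]1C[Si](C)(C)c1ccccc1.[I-] | intermediate
5 | (R)-3-{[dimethyl(phenyl)silyl]methyl}-4,4-dimethyl-2-methylidenecyclohexan-1-one | C=C1C(=O)CCC(C)(C)[C@H]1C[Si](C)(C)c1ccccc1 | intermediate
6 | (1S,3R)-3-{[dimethyl(phenyl)silyl]methyl}-4,4-dimethyl-2-methylidenecyclohexan-1-ol | C=C1[C@@H](O)CCC(C)(C)[C@H]1C[Si](C)(C)c1ccccc1 | intermediate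
7 | (1S,3R)-3-(hydroxymethyl)-4,4-dimethyl-2-methylidenecyclohexan-1-ol | C=C1[C@@H](O)CCC(C)(C)[C@H]1CO | intermediate
8 | bis(tert-butyldimethylsilyl) ether of 7 | C=C1[C@@H](O[Si](C)(C)C(C)(C)C)CCC(C)(C)[C@H]1CO[Si](C)(C)C(C)(C)C | intermediate
9 | (4S,8S)-4-[(tert-butyldimethylsilyl)oxy]-8-{[(tert-butyldimethylsilyl)oxy]methyl}-7,7-dimethyl-1-oxaspiro[2.5]octane (spiro-carbon epimers) | C1OC12[C@@H](O[Si](C)(C)C(C)(C)C)CCC(C)(C)[C@H]2CO[Si](C)(C)C(C)(C)C | intermediate
10 | 2,2,2-trifluoroethyl acrylate | C=CC(=O)OCC(F)(F)F | starting material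
11 | (6S,7R,11S)-11-[(tert-butyldimethylsilyl)oxy]-7-{[(tert-butyldimethylsilyl)oxy]methyl}-8,8-dimethyl-2-oxaspiro[5.5]undecan-3-one | O=C1CC[C@]2(CO1)[C@@H](O[Si](C)(C)C(C)(C)C)CCC(C)(C)[C@H]2CO[Si](C)(C)C(C)(C)C | intermediate
12 | diethyl diallylmalonate | C=CCC(CC=C)(C(=O)OCC)C(=O)OCC | starting material
13 | ethyl 2-allylpent-4-enoate | C=CCC(CC=C)C(=O)OCC | intermediate
14 | 2-allylpent-4-en-1-ol | C=CCC(CC=C)CO | intermediate
15 | 4-(iodomethyl)hepta-1,6-diene | C=CCC(CC=C)CI | intermediate
16 | lithium enolate of 11 (formed in situ) | [Li]OC1=CC[C@]2(CO1)[C@@H](O[Si](C)(C)C(C)(C)C)CCC(C)(C)[C@H]2CO[Si](C)(C)C(C)(C)C | intermediate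
17 | C8-(2-allylpent-4-enyl) spirolactone bis(silyl ether), C8 epimers | C=CCC(CC=C)CC1C[C@]2(COC1=O)[C@@H](O[Si](C)(C)C(C)(C)C)CCC(C)(C)[C@H]2CO[Si](C)(C)C(C)(C)C | intermediate
18 | lithium enolate of 17 (formed in situ) | [Li]OC1=C(CC(CC=C)CC=C)C[C@]2(CO1)[C@@H](O[Si](C)(C)C(C)(C)C)CCC(C)(C)[C@H]2CO[Si](C)(C)C(C)(C)C | intermediate
19 | C8-phenylselanyl derivative of 17 (formed in situ, C8 epimers) | C=CCC(CC=C)CC1([Se]c3ccccc3)C[C@]2(COC1=O)[C@@H](O[Si](C)(C)C(C)(C)C)CCC(C)(C)[C@H]2CO[Si](C)(C)C(C)(C)C | intermediate
20 | C8=C9 unsaturated spirolactone bis(silyl ether) diene | C=CCC(CC=C)CC1=C[C@]2(COC1=O)[C@@H](O[Si](C)(C)C(C)(C)C)CCC(C)(C)[C@H]2CO[Si](C)(C)C(C)(C)C | intermediate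
21 | C8=C9 unsaturated spirolactone C1,C6-diol diene | C=CCC(CC=C)CC1=C[C@]2(COC1=O)[C@@H](O)CCC(C)(C)[C@H]2CO | intermediate
22 | C8=C9 unsaturated spirolactone C1,C6-diacetate diene | C=CCC(CC=C)CC1=C[C@]2(COC1=O)[C@@H](OC(C)=O)CCC(C)(C)[C@H]2COC(C)=O | intermediate
23 | C8=C9 unsaturated spirolactone C1,C6-diacetate dialdehyde (key-step precursor) | O=CCC(CC=O)CC1=C[C@]2(COC1=O)[C@@H](OC(C)=O)CCC(C)(C)[C@H]2COC(C)=O | intermediate
24 | trivalent-samarium enolate with ring C closed (C11–O–SmI2, C8=C7–O–SmI2) and the second aldehyde arm free (formed in situ) | O=CC[C@@H]1C[C@H](O[Sm](I)I)[C@@H]2C(=C(O[Sm](I)I)OC[C@]23[C@@H](OC(C)=O)CCC(C)(C)[C@H]3COC(C)=O)C1 | intermediate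
25 | tetracyclic lactone 1,6-diacetate 11,15-diol (key-step product) | C1[C@H](O)[C@]23C[C@H]1C[C@H](O)[C@H]2[C@]1(COC3=O)[C@@H](OC(C)=O)CCC(C)(C)[C@H]1COC(C)=O | intermediate
26 | tetracyclic lactone 1,6-diacetate, C15 ketone, C11–OH free | C1C(=O)[C@]23C[C@H]1C[C@H](O)[C@H]2[C@]1(COC3=O)[C@@H](OC(C)=O)CCC(C)(C)[C@H]1COC(C)=O | intermediate
27 | C15–C16 trimethylsilyl enol ether, C11 trimethylsilyl ether of 26 (formed in situ) | C1=C(O[Si](C)(C)C)[C@]23C[C@H]1C[C@H](O[Si](C)(C)C)[C@H]2[C@]1(COC3=O)[C@@H](OC(C)=O)CCC(C)(C)[C@H]1COC(C)=O | intermediate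
28 | 16-[(dimethylamino)methyl] derivative of 26 (C16 epimers) | CN(C)CC1C(=O)[C@]23C[C@H]1C[C@H](O)[C@H]2[C@]1(COC3=O)[C@@H](OC(C)=O)CCC(C)(C)[C@H]1COC(C)=O | intermediate
29 | N-methyl quaternary ammonium iodide of 28 (formed in situ) | C[N+](C)(C)CC1C(=O)[C@]23C[C@H]1C[C@H](O)[C@H]2[C@]1(COC3=O)[C@@H](OC(C)=O)CCC(C)(C)[C@H]1COC(C)=O.[I-] | intermediate
30 | Rabdosin B | C=C1C(=O)[C@]23C[C@H]1C[C@H](O)[C@H]2[C@]1(COC3=O)[C@@H](OC(C)=O)CCC(C)(C)[C@H]1COC(C)=O | target

**Step count and risks**
Total: 19 steps. Longest linear sequence: 16 steps (steps 1–7 and 11–19, from 1 to 30); the iodide branch (steps 8–10) joins in step 11.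

1. Step 16. The ketyl may be captured by the second aldehyde (pinacol ring closure of the C13 arm), may add to the C5 face of C9, or the enolate may be protonated before it reaches the aldehyde. The fallback differentiates the arms by oxidation level and sets out from diene 22. Ring-closing metathesis (second-generation Grubbs catalyst, CH2Cl2, 40 °C) should give the cyclopent-3-enylmethyl lactone F1. Ozonolysis with a differentiating work-up (O3, NaHCO3, CH2Cl2–MeOH, −78 °C; then Ac2O, Et3N) should give the aldehyde–methyl ester F2 as both C13 epimers. With SmI2 (THF, −78 → 0 °C) the single aldehyde can only form the ketyl that closes ring C, and the samarium enolate is then acylated by the ester arm (Claisen-type nucleophilic acyl substitution). This comes back to the route at 26 with the C15 ketone already in place, so pinacol closure is excluded and step 17 is not needed. The price is that only the C13 epimer whose ester arm can reach C8 closes ring D; the other is separated as a monocyclic hydroxy lactone.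

2. Step 17. The oxidant may fail to discriminate between the two hindered secondary carbinols, giving oxidation at C11 or over-oxidation. The fallback sets out from 25 and replaces selective oxidation by selective reduction. Excess Dess–Martin periodinane should give the 11,15-dione F3. LiAlH(Ot-Bu)3 (THF, −78 °C) should then reduce the C11 cyclohexanone from the face away from the C15–C16 bridge (axial alcohol, as with 3-oxobicyclo[3.2.1]octanes), while the neopentyl C15 ketone next to quaternary C8 is left. This comes back at 26.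

3. Step 1. The bulky silylmethyl Grignard reagent may add to the 4,4-disubstituted enone with low enantioselectivity or poor catalyst turnover. The fallback sets out from 6 of insufficient enantiomeric purity and uses enzymatic kinetic resolution. Candida antarctica lipase B with vinyl acetate in t-BuOMe should, following the usual enantiopreference of lipases for secondary alcohols, acetylate the (1R,3S) antipode to acetate F4, and unreacted (1S,3R)-6 is recovered, coming back at 6. If the chiral catalyst does not turn over at all, the same addition with CuI and Me3SiCl without ligand supplies racemic material for this resolution.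

**Further compounds**
F1 | step 16 | cyclopent-3-en-1-ylmethyl analogue of 22 (C8=C9 unsaturated spirolactone diacetate) | C1=CCC(C1)CC1=C[C@]2(COC1=O)[C@@H](OC(C)=O)CCC(C)(C)[C@H]2COC(C)=O
F2 | step 16 | aldehyde–methyl ester analogue of 23 (C13 epimers) | COC(=O)CC(CC=O)CC1=C[C@]2(COC1=O)[C@@H](OC(C)=O)CCC(C)(C)[C@H]2COC(C)=O
F3 | step 17 | tetracyclic lactone 1,6-diacetate 11,15-dione | C1C(=O)[C@]23C[C@H]1CC(=O)[C@H]2[C@]1(COC3=O)[C@@H](OC(C)=O)CCC(C)(C)[C@H]1COC(C)=O
F4 | step 1 | (1R,3S)-3-{[dimethyl(phenyl)silyl]methyl}-4,4-dimethyl-2-methylidenecyclohexyl acetate | C=C1[C@H](OC(C)=O)CCC(C)(C)[C@@H]1C[Si](C)(C)c1ccccc1
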